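**Retrosynthetic overview**
- Jaspaquinol ⇐ its diacetate. The ester cleavage comes last, so the hydroquinone stays masked through the acid step.
- Key disconnection: the C10–C15 σ-bond of the trimethylcyclohexene (geranylgeranyl numbering), opened to the all-E acyclic geranylgeranylhydroquinone diacetate. Forward, this is proton-initiated closure of the terminal isopropylidene unit onto the 10,11-olefin with loss of H-10, the presumed biosynthetic ring closure, done late on the complete C26 skeleton.
- Acyclic precursor ⇐ hydroquinone + (2E,6E,10E)-geranylgeraniol by Friedel–Crafts C-allylation (the biosynthetic prenylation), acetylated in the same flask.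
- Ring order: the benzene ring is bought; the only ring formed is the cyclohexene, in the second of three steps. Both chain E-olefins come from geranylgeraniol and are never rebuilt.

Assumption: jaspaquinol has no stereocentre, so the stereochemical task is the (2E,6E) geometry of the two chain olefins.

**Step 1**
Reactants: 1 hydroquinone; 2 (2E,6E,10E)-geranylgeraniol
Product: 4 2-[(2E,6E,10E)-3,7,11,15-tetramethylhexadeca-2,6,10,14-tetraen-1-yl]-1,4-phenylene diacetate, via geranylgeranylhydroquinone 3 (not isolated)
Conditions: 1 (3 equiv), BF3·OEt2 (0.3 equiv), 1,4-dioxane, 20 °C; then pyridine, Ac2O, 4-(dimethylamino)pyridine (cat.), 20 °C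
Reagents that add atoms: acetic anhydride, CC(=O)OC(C)=O
Why: Friedel–Crafts C-allylation: BF3·OEt2 ionises the allylic alcohol and hydroquinone (four equivalent positions, excess suppresses dialkylation) attacks the primary terminus of the allyl cation with the 2E geometry retained; acetylation in the same flask masks the phenols so that no chroman can form under acid in step 2.

**Step 2**
Reactants: 4 2-[(2E,6E,10E)-3,7,11,15-tetramethylhexadeca-2,6,10,14-tetraen-1-yl]-1,4-phenylene diacetate
Product: 5 2-[(2E,6E)-3,7-dimethyl-9-(2,6,6-trimethylcyclohex-1-en-1-yl)nona-2,6-dien-1-yl]-1,4-phenylene diacetate (jaspaquinol diacetate)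
Conditions: H2SO4 (cat.), AcOH, 15 °C, stopped at ca. 60% conversion; AgNO3–SiO2 chromatography (recovered 4 recycled)
Reagents that add atoms: none
Why: Proposed new method: the terminal isopropylidene is the most accessible and electron-rich olefin (C2=C3 is inductively deactivated by the diacetoxybenzyl group and its cation has no productive six-membered closure), so Markovnikov protonation at C14 with concerted attack of the 10,11-olefin (Stork–Eschenmoser cation–olefin cyclisation) gives the tertiary C11 cation, which in acetic acid loses a proton or is captured by solvent faster than the chain can fold for a second closure, and re-ionisation of the tertiary acetate and the less substituted ring olefins drains the monocycle toward the tetrasubstituted olefin by loss of H-10; closest known reaction type: H2SO4–AcOH cyclisation of geranyl derivatives (geranyl aryl sulfones to β-cyclogeranyl sulfones) and the stepwise acid cyclisation of farnesyl compounds that halts at monocyclofarnesyl products; no stereocentre is formed and the aryl acetates are inert in AcOH.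

**Step 3**
Reactants: 5 jaspaquinol diacetate
Product: 6 jaspaquinol, 2-[(2E,6E)-3,7-dimethyl-9-(2,6,6-trimethylcyclohex-1-en-1-yl)nona-2,6-dien-1-yl]benzene-1,4-diol
Conditions: K2CO3 (cat.), degassed MeOH, 0 °C to 20 °C, Ar; aq. NH4Cl/Na2S2O4 work-up
Reagents that add atoms: none
Why: Base-catalysed transesterification (methanolysis) of the two aryl acetates; the olefins are inert to K2CO3/MeOH, and exclusion of air with a dithionite work-up keeps the hydroquinone from oxidising to the quinone.

**Compound list**
1 | hydroquinone (benzene-1,4-diol) | Oc1ccc(O)cc1 | starting material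
2 | (2E,6E,10E)-geranylgeraniol, (2E,6E,10E)-3,7,11,15-tetramethylhexadeca-2,6,10,14-tetraen-1-ol | CC(C)=CCC/C(C)=C/CC/C(C)=C/CC/C(C)=C/CO | starting material
3 | geranylgeranylhydroquinone, 2-[(2E,6E,10E)-3,7,11,15-tetramethylhexadeca-2,6,10,14-tetraen-1-yl]benzene-1,4-diol (not isolated) | CC(C)=CCC/C(C)=C/CC/C(C)=C/CC/C(C)=C/Cc1cc(O)ccc1O | intermediate
4 | 2-[(2E,6E,10E)-3,7,11,15-tetramethylhexadeca-2,6,10,14-tetraen-1-yl]-1,4-phenylene diacetate | CC(C)=CCC/C(C)=C/CC/C(C)=C/CC/C(C)=C/Cc1cc(OC(C)=O)ccc1OC(C)=O | intermediate
5 | jaspaquinol diacetate, 2-[(2E,6E)-3,7-dimethyl-9-(2,6,6-trimethylcyclohex-1-en-1-yl)nona-2,6-dien-1-yl]-1,4-phenylene diacetate | CC1=C(CC/C(C)=C/CC/C(C)=C/Cc2cc(OC(C)=O)ccc2OC(C)=O)C(C)(C)CCC1 | intermediate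
6 | jaspaquinol | CC1=C(CC/C(C)=C/CC/C(C)=C/Cc2cc(O)ccc2O)C(C)(C)CCC1 | target

**Total step count:** 3. **Longest linear sequence:** 3.

**Steps most likely to fail**

Step 2 (highest risk). Four things can go wrong:
- The ring double bond may end up in the less substituted positions. Kinetic proton loss from this hindered cation usually favours those isomers, so 5 may be a minor component.
- A second closure onto the 6,7-olefin would give bicyclic diacetates.
- Initiation at the 10,11-olefin would give other skeletons.
- Reversible protonation could erode the E geometry of the chain olefins.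

The fallback sets out from hydroquinone 1 and comes back at diacetate 5. It closes the ring one prenyl level earlier, where no second olefin can intercept the cation and full thermodynamic control is allowed. Geranyl bromide and PhSO2Na in DMF give geranyl phenyl sulfone F1. H2SO4–AcOH cyclises it (the same cation–olefin closure) to β-cyclogeranyl phenyl sulfone F2, the tetrasubstituted olefin being the equilibrium product. Geranyl acetate is oxidised at its terminal E-methyl group (SeO2 cat., t-BuOOH, CH2Cl2) to (2E,6E)-8-hydroxygeranyl acetate F3, and CBr4/PPh3 converts this into (2E,6E)-8-bromogeranyl acetate F4. The lithio derivative of F2 (n-BuLi, THF, −78 °C) is alkylated with F4 to give the racemic sulfone acetate F5. K2CO3/MeOH gives hydroxy sulfone F6, and Na(Hg)/Na2HPO4 in MeOH removes the sulfonyl group to give the monocyclic diterpene alcohol F7. Friedel–Crafts allylation of 1 with F7 and acetylation, under the conditions of step 1, gives 5.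

Step 1. The Friedel–Crafts allylation typically gives modest yields. By-products are dialkylated material, O-alkylated material, chromans and some 2Z isomer.

The fallback sets out from 1 and 2 and comes back at 3, which is then acetylated to 4 as in step 1. Directed ortho-metalation and SN2 alkylation replace the electrophilic substitution. Hydroquinone 1 is converted (NaH, chloromethyl methyl ether, DMF) into 1,4-bis(methoxymethoxy)benzene F8. Geraniol 2 is converted (PBr3, Et2O, −10 °C) into (2E,6E,10E)-geranylgeranyl bromide F9. F8 is lithiated next to an acetal oxygen (n-BuLi, Me2NCH2CH2NMe2, THF, 0 °C) and, after addition of CuBr·SMe2, alkylated with F9 to give the bis(methoxymethyl) ether of geranylgeranylhydroquinone F10. HCl (cat.) in MeOH at 20 °C removes both acetals to give 3.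

Step 3. The free hydroquinone may be partly oxidised during methanolysis or chromatography, giving hydroquinone/quinone mixtures.

The fallback sets out from 5 and comes back at 6. It takes the material deliberately through the quinone level. Methanolysis of 5 (K2CO3, MeOH) followed by Ag2O in Et2O gives jaspaquinone F11, which is stable to air and silica and is purified at this stage. Reduction with aqueous Na2S2O4 in THF under Ar then gives 6 without further chromatography.

**Further compounds**
F1 | step 2 | geranyl phenyl sulfone, {[(2E)-3,7-dimethylocta-2,6-dien-1-yl]sulfonyl}benzene | CC(C)=CCC/C(C)=C/CS(=O)(=O)c1ccccc1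
F2 | step 2 | β-cyclogeranyl phenyl sulfone, {[(2,6,6-trimethylcyclohex-1-en-1-yl)methyl]sulfonyl}benzene | CC1=C(CS(=O)(=O)c2ccccc2)C(C)(C)CCC1
F3 | step 2 | (2E,6E)-8-hydroxy-3,7-dimethylocta-2,6-dien-1-yl acetate | OC/C(C)=C/CC/C(C)=C/COC(C)=O
F4 | step 2 | (2E,6E)-8-bromo-3,7-dimethylocta-2,6-dien-1-yl acetate | BrC/C(C)=C/CC/C(C)=C/COC(C)=O
F5 | step 2 | (2E,6E)-3,7-dimethyl-9-(phenylsulfonyl)-9-(2,6,6-trimethylcyclohex-1-en-1-yl)nona-2,6-dien-1-yl acetate (racemic) | CC1=C(C(C/C(C)=C/CC/C(C)=C/COC(C)=O)S(=O)(=O)c2ccccc2)C(C)(C)CCC1
F6 | step 2 | (2E,6E)-3,7-dimethyl-9-(phenylsulfonyl)-9-(2,6,6-trimethylcyclohex-1-en-1-yl)nona-2,6-dien-1-ol (racemic) | CC1=C(C(C/C(C)=C/CC/C(C)=C/CO)S(=O)(=O)c2ccccc2)C(C)(C)CCC1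
F7 | step 2 | (2E,6E)-3,7-dimethyl-9-(2,6,6-trimethylcyclohex-1-en-1-yl)nona-2,6-dien-1-ol | CC1=C(CC/C(C)=C/CC/C(C)=C/CO)C(C)(C)CCC1
F8 | step 1 | 1,4-bis(methoxymethoxy)benzene | COCOc1ccc(OCOC)cc1
F9 | step 1 | (2E,6E,10E)-geranylgeranyl bromide | CC(C)=CCC/C(C)=C/CC/C(C)=C/CC/C(C)=C/CBr
F10 | step 1 | 2-[(2E,6E,10E)-3,7,11,15-tetramethylhexadeca-2,6,10,14-tetraen-1-yl]-1,4-bis(methoxymethoxy)benzene | CC(C)=CCC/C(C)=C/CC/C(C)=C/CC/C(C)=C/Cc1cc(OCOC)ccc1OCOC
F11 | step 3 | jaspaquinone, 2-[(2E,6E)-3,7-dimethyl-9-(2,6,6-trimethylcyclohex-1-en-1-yl)nona-2,6-dien-1-yl]cyclohexa-2,5-diene-1,4-dione | CC1=C(CC/C(C)=C/CC/C(C)=C/CC2=CC(=O)C=CC2=O)C(C)(C)CCC1
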